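## The problem

Labels used throughout: ring A is C1 (C=O), C2, C3 (CH3), C4, C5, C6 (CH3, S). The side chain on C2 is C7, C8 (=CHCl) and C9 (CH2N). The acyl chain is C1'–C12' with an E C4'=C5' olefin and OCH3 on C7' (S).

The target is a secondary amide of a skipped-olefin methoxy acid with an allylic amine whose central carbon C7 sits on the alpha carbon of a tetrasubstituted cyclohexenone.

The hardest element is the unit C2–C7=C8. A fully substituted enone carbon is bonded to a trisubstituted chloro-olefin, and its chlorine must stand cis to ring A (E). The diene is twisted and crowded, and no thermodynamic bias can be relied on to choose between the two olefin isomers.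

C6 is a lone stereocentre alpha to the ketone. It is epimerisable and too far from C7' for either centre to control the other, and the epimers would hardly be separable. It must therefore be set absolutely and then see as little acid and base as possible.

C7' and the E C4'=C5' olefin are a classical, separate problem.

The vinyl chloride forbids dissolving metals and late exposure to zerovalent metals. A free amine on C9 facing the C1 ketone would condense to a pyrroline, so nitrogen must be acylated before C1 is a ketone.

The feature that opens the problem is the string O=C1–C2–C7=C8(Cl). Once C2 is read as sp3, the C1 oxygen is homoallylic to the chloro-olefin. That is the product pattern of an aldehyde allylboration with an alpha-chloroallylboronate. Because C1 and C3 of ring A are 1,5-related through C6–C5–C4, the same carbon C2 can afterwards close ring A by aldol condensation.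

## Retrosynthesis

**C2=C3 (26 to 24, by way of 25).** Ring A is opened at its only double bond. This is the one ring cut that gives two carbonyl groups in a 1,5-relation and leaves both C6 and C7=C8 untouched. Cutting C1–C6 or C5–C6 would drag the stereocentre into the ring closure, and cutting C2–C7 leads to Alternative 1. Compound 24 is acyclic, and its C2–H2 is activated twice (alpha to C1=O, allylic to C7=C8). The forward reaction must enolise at C2 only, attack C3 and lose water, without touching C6 or moving C7=C8.

**C1=O to C1–OH, and N–C1' (24 to 23 to 13 + 21).** Lowering C1 to the carbinol removes the acidity of C6–H and C2–H and exposes the homoallylic alcohol retron. The amide is cut at this level and not at the end, so that the amine set free from 13 (as salt 22) meets only a carbinol. The molecule falls into two halves of similar size. The forward steps need only N-over-O acylation and a neutral oxidation.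

**C1–C2 together with the geometry of C7=C8 (13 to 3 + 11, and 11 to 7 + 8).** This is the key cut. Allyl transfer from boron forms C1–C2 and creates C7=C8 in the same closed transition state, so the position of chlorine is decided there and not in a separate olefination or coupling. Boronate 11 comes from achiral alkenylboronate 7 by insertion of one carbon (C8) taken from dichloromethane 8. The precursors are a six-carbon keto aldehyde, a three-carbon boronate and a solvent. The forward reaction must place chlorine cis to C2, choose the aldehyde over the ketone, and leave C6 alone. Control at C1 is not asked for.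

**C5–C6 (3 to 1 + 2).** The 1,5-dicarbonyl pattern of 3 is a Michael retron. Cutting at C5–C6 makes C6 the nucleophilic carbon of propanal, where enamine catalysis can set it. Both partners are bulk chemicals.

**C7–B and N–C9 (7 to 6 to 4 + 5).** Boron is placed on the internal carbon of a terminal alkyne, so the alkyne terminus becomes C2. The imidodicarbonate provides a nitrogen without N–H for the organolithium step.

**C2'–C3' (21 to 20 to 18).** The gamma,delta-unsaturated ester is a Claisen retron. The [3,3] shift through ketene acetal 19 sets the E olefin from a stereorandom allylic alcohol, which a cross-metathesis at C4'=C5' would not do cleanly.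

**C5'–vinyl and C7'–O (18 to 16 to 15 to 14).** A vinyl nucleophile on the aldehyde level of 16 (aldehyde 17), O-methylation, and asymmetric hydrogenation of commercial keto ester 14 trace C7' back to a catalytic step whose sense of induction is well established.

## Roads not taken

**Alternative 1:** Cut the amide and the sp2–sp2 bond C2–C7. This is the most obvious plan.
- Forward key step: palladium-catalysed Stille (or Suzuki) coupling of iodoenone A1 with stannane A2, then N-deprotection and acylation with 21.
- The geometry problem is only moved. A2 must itself be made as one isomer with tin and chlorine cis.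
- The coupling joins a carbon flanked by C=O and C3–CH3 to a 1,1-disubstituted alkenyl metal, which is a very crowded union. Zerovalent palladium can also insert into the C8–Cl bond of the product.
- A1 requires enantiopure ring A from the outset, and the labile C6 is carried through iodination and a hot, basic coupling.
- After deprotection, a free amine faces C1=O.
- The chosen plan needs no preformed ring and no stereodefined alkenyl metal.

**Alternative 2:** Cut C7=C8.
- Forward key step: chloromethylene Wittig olefination of the 2-acyl enone A3.
- Nothing in A3 tells the two sides of the ketone apart, because ring A and C9 are both branched neighbours. An olefin mixture is expected at the last step, where the isomers differ least.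
- The ketone is hindered and part of a vinylogous 1,3-dicarbonyl system with acidic C9–H and C6–H, so a basic, non-stabilised ylide would enolise it and endanger C6.
- The chosen plan decides the geometry early, in a cyclic transition state, on a small molecule.

**Alternative 3:** Cut C2=C3 and C7=C8 at once (enyne-metathesis retron).
- Forward key step: ring-closing skeletal reorganisation of the 1,7-enyne A4, in which C8HCl moves from C3 to C7, by a pi-acid or a ruthenium alkylidene. The step is atom-economical and in principle stereospecific.
- The ynone is polarised the wrong way, since C7 and not C2 is its electrophilic carbon.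
- A chloro-olefin is a poor pi-nucleophile.
- A ruthenium carrier would have to bear a chloromethylidene ligand, which is prone to decomposition.
- The formal [2+2]/conrotatory opening would have to turn both chlorine and the C3 methyl group inwards.
- The Z-chloro-olefin of A4 needs its own stereoselective synthesis.
- The chosen plan reaches the same two bonds with known reaction types.

Key step: step 4

Assumption: the sense of induction in step 1 follows the accepted enamine model for 2-(diarylmethyl)pyrrolidine catalysts (attack on the face remote from the diarylmethyl group). This model assigns the (R)-catalyst to (S)-3.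

## Steps

Step 1
Reactants: 1 propanal; 2 but-3-en-2-one (methyl vinyl ketone)
Product: 3 (2S)-2-methyl-5-oxohexanal
Conditions: (R)-2-[methoxy(diphenyl)methyl]pyrrolidine (5 mol %), ethyl 3,4-dihydroxybenzoate (20 mol %), neat, 4 °C; product used promptly
Reagents that add atoms: none
Why: Enamine-catalysed asymmetric Michael addition of an aldehyde to a vinyl ketone; the catalyst-bound nucleophile is attacked by 2 on the face remote from the methoxydiphenylmethyl group, which for the (R)-catalyst should set C6 as S, and the catechol co-catalyst activates 2 by hydrogen bonding so that self-aldolisation of 1 is outrun.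

Step 2
Reactants: 4 3-bromoprop-1-yne (propargyl bromide); 5 di-tert-butyl iminodicarboxylate
Product: 6 di-tert-butyl N-(prop-2-yn-1-yl)imidodicarbonate
Conditions: K2CO3, DMF, 20 °C
Reagents that add atoms: none
Why: SN2 N-alkylation of the acidic imidodicarbonate (Gabriel-type amine synthesis); the product has no N–H, which the organolithium chemistry of step 4 requires.

Step 3
Reactants: 6 di-tert-butyl N-(prop-2-yn-1-yl)imidodicarbonate
Product: 7 di-tert-butyl N-[2-(4,4,5,5-tetramethyl-1,3,2-dioxaborolan-2-yl)prop-2-en-1-yl]imidodicarbonate
Conditions: bis(pinacolato)diboron, MeOH (1.1 equiv), chloro[1,3-bis(2,4,6-trimethylphenyl)imidazolidin-2-ylidene]copper (5 mol %), NaOt-Bu (5 mol %), THF, −50 to −15 °C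
Reagents that add atoms: bis(pinacolato)diboron CC1(C)OB(OC1(C)C)B2OC(C)(C)C(C)(C)O2
Why: Copper-catalysed protoboration of a terminal alkyne (syn borylcupration, then protonolysis by methanol); with an N-aryl carbene ligand and an inductively withdrawing propargylic nitrogen, boron should go to the internal carbon (future C7) and copper to the terminus (future C2).

Step 4
Reactants: 7 di-tert-butyl N-[2-(4,4,5,5-tetramethyl-1,3,2-dioxaborolan-2-yl)prop-2-en-1-yl]imidodicarbonate; 8 dichloromethane; 3 (2S)-2-methyl-5-oxohexanal
Product: 13 di-tert-butyl N-[(2E,5S)-2-(chloromethylidene)-4-hydroxy-5-methyl-8-oxononyl]imidodicarbonate (both C4 epimers), via dichloromethyllithium 9 (not isolated), via lithium dichloromethylborate 10 (not isolated), via racemic alpha-chloroallylboronate 11 (not isolated), via O-boryl adduct 12 (not isolated)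
Conditions: 8, n-BuLi, THF, −100 °C; add 7, −100 to 20 °C; then 3, 20 to 40 °C; aq. NaHCO3
Reagents that add atoms: none
Why: Matteson homologation followed in the same flask by allylboration: 9 adds to the boron of 7, and on warming the alkenyl group of 10 migrates from boron to carbon with loss of chloride to give racemic 11, in which C8 (from 8) carries chlorine and boron. Compound 11 then transfers its allyl unit to the aldehyde carbon of 3 through a closed six-membered chair (B, O, C1, C2, C7, C8), forming C1–C2 and moving the double bond to C7=C8, and hydrolysis of 12 gives 13. The closest known reaction type is the addition of alpha-chloroallyl pinacol boronates to aldehydes, which gives homoallylic alcohols whose chloro-olefin has chlorine cis to the new chain. Geometry is controlled by the position of chlorine on C8 in the chair: axial chlorine avoids the gauche contact and dipole repulsion with the pinacolate oxygens, and equatorial chlorine would in addition be pressed against the C9 substituent on C7 (A(1,2) strain), so chlorine should end cis to C2 and trans to C9, that is E. No ring is closed in this step; ring A is closed in step 12. The one new stereocentre (C1) is not controlled and need not be, since both enantiomers of 11 and both aldehyde faces give the same olefin geometry and the C1 epimers converge on 24 in step 11. The step needs aldehyde-over-ketone selectivity, secured because uncatalysed pinacol allylboronates do not add to methyl ketones at this temperature, and it needs C6 to hold, secured by a neutral, amine-free medium (butyllithium, not an amide base, makes 9).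

Step 5
Reactants: 14 methyl 3-oxooctanoate
Product: 15 methyl (3S)-3-hydroxyoctanoate
Conditions: H2 (50 bar), RuCl2[(S)-BINAP] (0.1 mol %), MeOH, 50 °C
Reagents that add atoms: none
Why: Noyori asymmetric hydrogenation of a beta-keto ester; chelation of the keto ester to the (S)-BINAP ruthenium hydride exposes one carbonyl face and should give the 3S alcohol (future C7').

Step 6
Reactants: 15 methyl (3S)-3-hydroxyoctanoate
Product: 16 methyl (3S)-3-methoxyoctanoate
Conditions: MeI, Ag2O, MeCN, 40 °C, dark
Reagents that add atoms: iodomethane CI
Why: Silver-oxide-mediated O-methylation (Purdie methylation) runs without free alkoxide, so neither retro-aldol cleavage nor beta-elimination of the beta-hydroxy ester should intervene; C7' is not touched.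

Step 7
Reactants: 16 methyl (3S)-3-methoxyoctanoate
Product: 18 (5S)-5-methoxydec-1-en-3-ol (both C3 epimers), via (3S)-3-methoxyoctanal 17 (not isolated)
Conditions: i-Bu2AlH (1.05 equiv), CH2Cl2, −78 °C; then CH2=CHMgBr (THF), −78 to 0 °C; aq. work-up
Reagents that add atoms: vinylmagnesium bromide C=C[Mg]Br
Why: Half-reduction of the ester and 1,2-addition of the Grignard reagent to 17 as it is released avoid isolating an elimination-prone beta-methoxy aldehyde; the new carbinol centre forms without control, which is harmless because step 8 erases it.

Step 8
Reactants: 18 (5S)-5-methoxydec-1-en-3-ol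
Product: 20 ethyl (4E,7S)-7-methoxydodec-4-enoate, via mixed ketene acetal 19 (not isolated)
Conditions: MeC(OEt)3 (excess), EtCO2H (cat.), 140 °C, EtOH distilled off
Reagents that add atoms: triethyl orthoacetate CCOC(C)(OCC)OCC
Why: Johnson–Claisen rearrangement: 18 exchanges into the orthoester, loses ethanol to 19 and rearranges through a chair with the C6' chain equatorial, so both carbinol epimers funnel into the E C4'=C5' olefin; C7' is a spectator.

Step 9
Reactants: 20 ethyl (4E,7S)-7-methoxydodec-4-enoate
Product: 21 (4E,7S)-7-methoxydodec-4-enoic acid
Conditions: LiOH, THF–H2O, 20 °C; then 1 M HCl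
Reagents that add atoms: lithium hydroxide [Li+].[OH-]
Why: Saponification; no stereocentre is alpha to the carboxyl group and the isolated olefin does not migrate under these conditions.

Step 10
Reactants: 13 di-tert-butyl N-[(2E,5S)-2-(chloromethylidene)-4-hydroxy-5-methyl-8-oxononyl]imidodicarbonate; 21 (4E,7S)-7-methoxydodec-4-enoic acid
Product: 23 (4E,7S)-N-[(2E,5S)-2-(chloromethylidene)-4-hydroxy-5-methyl-8-oxononyl]-7-methoxydodec-4-enamide (both C4 epimers), via ammonium trifluoroacetate 22 (not isolated)
Conditions: CF3CO2H–CH2Cl2 (trace H2O), 0 to 20 °C, evaporate; then 21, EDC, HOBt (cat.), i-Pr2NEt, CH2Cl2, 0 to 20 °C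
Reagents that add atoms: none
Why: Acidolysis of both Boc groups, then carbodiimide/HOBt amide coupling, in which the amine is acylated far faster than the secondary alcohol. Nitrogen is capped while C1 is still a carbinol, so a free amine never faces a C1 ketone, and the trace of water keeps the delta-hydroxy ketone from dehydrating to a dihydropyran.

Step 11
Reactants: 23 (4E,7S)-N-[(2E,5S)-2-(chloromethylidene)-4-hydroxy-5-methyl-8-oxononyl]-7-methoxydodec-4-enamide
Product: 24 (4E,7S)-N-[(2E,5S)-2-(chloromethylidene)-5-methyl-4,8-dioxononyl]-7-methoxydodec-4-enamide
Conditions: Dess–Martin periodinane, NaHCO3, CH2Cl2, 0 to 20 °C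
Reagents that add atoms: none
Why: Dess–Martin oxidation under bicarbonate buffer is neutral and fast, so the beta,gamma-unsaturated ketone should form without migration of C7=C8 and without enolisation at C6; the two C1 epimers become one compound.

Step 12
Reactants: 24 (4E,7S)-N-[(2E,5S)-2-(chloromethylidene)-5-methyl-4,8-dioxononyl]-7-methoxydodec-4-enamide
Product: 26 (4E,7S)-N-{(2E)-3-chloro-2-[(5S)-2,5-dimethyl-6-oxocyclohex-1-en-1-yl]prop-2-en-1-yl}-7-methoxydodec-4-enamide (target), via ketol 25 (not isolated)
Conditions: NaOMe (0.2 equiv), MeOH, 0 °C, short contact; pH 7 buffer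
Reagents that add atoms: none
Why: Intramolecular aldol condensation (six-membered enolexo closure, then E1cB loss of water from 25): C2–H is alpha to C1=O and allylic, hence far more acidic than C6–H or the methyl ketone protons, so catalytic methoxide at 0 °C should enolise 24 at C2 only and C2 attacks the unhindered C3 ketone. Secondary-amine catalysts are avoided because they would activate the methyl ketone as an enamine and close the ring the other way round; short contact and a buffered quench protect C6.

## Compound list

1 | propanal | CCC=O | starting material
2 | but-3-en-2-one (methyl vinyl ketone) | C=CC(C)=O | starting material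
3 | (2S)-2-methyl-5-oxohexanal | CC(=O)CC[C@H](C)C=O | intermediate
4 | 3-bromoprop-1-yne (propargyl bromide) | C#CCBr | starting material
5 | di-tert-butyl iminodicarboxylate | CC(C)(C)OC(=O)NC(=O)OC(C)(C)C | starting material
6 | di-tert-butyl N-(prop-2-yn-1-yl)imidodicarbonate | C#CCN(C(=O)OC(C)(C)C)C(=O)OC(C)(C)C | intermediate
7 | di-tert-butyl N-[2-(4,4,5,5-tetramethyl-1,3,2-dioxaborolan-2-yl)prop-2-en-1-yl]imidodicarbonate | C=C(CN(C(=O)OC(C)(C)C)C(=O)OC(C)(C)C)B1OC(C)(C)C(C)(C)O1 | intermediate
8 | dichloromethane | ClCCl | starting material
9 | dichloromethyllithium | [Li]C(Cl)Cl | intermediate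
10 | lithium (dichloromethyl)borate of 7 | [Li+].C=C(CN(C(=O)OC(C)(C)C)C(=O)OC(C)(C)C)[B-]1(C(Cl)Cl)OC(C)(C)C(C)(C)O1 | intermediate
11 | di-tert-butyl N-[3-chloro-2-methylidene-3-(4,4,5,5-tetramethyl-1,3,2-dioxaborolan-2-yl)propyl]imidodicarbonate (racemic) | C=C(CN(C(=O)OC(C)(C)C)C(=O)OC(C)(C)C)C(Cl)B1OC(C)(C)C(C)(C)O1 | intermediate
12 | O-(pinacolatoboryl) derivative of 13 (both C4 epimers) | CC(C)(C)OC(=O)N(C(=O)OC(C)(C)C)C/C(=C/Cl)CC(OB1OC(C)(C)C(C)(C)O1)[C@@H](C)CCC(C)=O | intermediate
13 | di-tert-butyl N-[(2E,5S)-2-(chloromethylidene)-4-hydroxy-5-methyl-8-oxononyl]imidodicarbonate (both C4 epimers) | CC(C)(C)OC(=O)N(C(=O)OC(C)(C)C)C/C(=C/Cl)CC(O)[C@@H](C)CCC(C)=O | intermediate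
14 | methyl 3-oxooctanoate | CCCCCC(=O)CC(=O)OC | starting material
15 | methyl (3S)-3-hydroxyoctanoate | CCCCC[C@@H](CC(=O)OC)O | intermediate
16 | methyl (3S)-3-methoxyoctanoate | CCCCC[C@@H](CC(=O)OC)OC | intermediate
17 | (3S)-3-methoxyoctanal | CCCCC[C@@H](CC=O)OC | intermediate
18 | (5S)-5-methoxydec-1-en-3-ol (both C3 epimers) | CCCCC[C@@H](CC(O)C=C)OC | intermediate
19 | (5S)-3-[(1-ethoxyethenyl)oxy]-5-methoxydec-1-ene (mixed ketene acetal) | CCCCC[C@@H](CC(OC(=C)OCC)C=C)OC | intermediate
20 | ethyl (4E,7S)-7-methoxydodec-4-enoate | CCCCC[C@@H](C/C=C/CCC(=O)OCC)OC | intermediate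
21 | (4E,7S)-7-methoxydodec-4-enoic acid | CCCCC[C@@H](C/C=C/CCC(=O)O)OC | intermediate
22 | (2E,5S)-2-(chloromethylidene)-4-hydroxy-5-methyl-8-oxononan-1-aminium trifluoroacetate (both C4 epimers) | [NH3+]C/C(=C/Cl)CC(O)[C@@H](C)CCC(C)=O.[O-]C(=O)C(F)(F)F | intermediate
23 | (4E,7S)-N-[(2E,5S)-2-(chloromethylidene)-4-hydroxy-5-methyl-8-oxononyl]-7-methoxydodec-4-enamide (both C4 epimers) | CCCCC[C@@H](C/C=C/CCC(=O)NC/C(=C/Cl)CC(O)[C@@H](C)CCC(C)=O)OC | intermediate
24 | (4E,7S)-N-[(2E,5S)-2-(chloromethylidene)-5-methyl-4,8-dioxononyl]-7-methoxydodec-4-enamide | CCCCC[C@@H](C/C=C/CCC(=O)NC/C(=C/Cl)CC(=O)[C@@H](C)CCC(C)=O)OC | intermediate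
25 | (4E,7S)-N-{(2E)-3-chloro-2-[(3S)-6-hydroxy-3,6-dimethyl-2-oxocyclohexyl]prop-2-en-1-yl}-7-methoxydodec-4-enamide (ketol, mixture at the two new centres) | CCCCC[C@@H](C/C=C/CCC(=O)NC/C(=C/Cl)C1C(=O)[C@@H](C)CCC1(C)O)OC | intermediate
26 | (4E,7S)-N-{(2E)-3-chloro-2-[(5S)-2,5-dimethyl-6-oxocyclohex-1-en-1-yl]prop-2-en-1-yl}-7-methoxydodec-4-enamide | CCCCC[C@@H](C/C=C/CCC(=O)NC/C(=C/Cl)C1=C(C)CC[C@H](C)C1=O)OC | target

## Step count and least certain steps

Total step count: 12. Longest linear sequence: 8 steps (steps 5 to 12, from 14). The other two branches reach 13 in two steps (from 1 and 2) and three steps (from 4 and 5).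

**Step 4 (key step).** The most likely failure is slow allyl transfer.
- Boronate 11 is a pinacol ester that is branched at C7 and carries an electron-withdrawing chlorine on C8, so the transfer may need days or warming.
- During that time, enolisation of the alpha-branched aldehyde (erosion at C6) and 1,3-migration of boron can compete. A looser transition state would also erode the olefin geometry.
- The fallback sets out from 11 and comes back at 13. The homologation is worked up and 11 is isolated. It is turned with KHF2 in aqueous methanol into potassium {1-chloro-2-[bis(tert-butoxycarbonyl)aminomethyl]prop-2-en-1-yl}trifluoroborate F1. F1 is combined with 3 and BF3·OEt2 in CH2Cl2 at −78 °C. The allyl group is then delivered from a far more Lewis acidic boron centre through the same closed chair at low temperature, and aqueous work-up gives 13.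

**Step 12.** The most likely failures are two enolisation processes.
- Enolisation toward C6 in the product would cause epimerisation, to which 6-alkyl-3-methylcyclohexenones are prone.
- Gamma-protonation of the C2 dienolate would move C7=C8 into conjugation and, on return, scramble its geometry.
- The fallback sets out from 24 and comes back at 26. Diketone 24 is enolised under non-equilibrating, aprotic conditions with TiCl4 (enough to saturate amide and ether) and Bu3N in CH2Cl2 at −78 °C. The titanium enolate closes to ketol 25, which is isolated. Acetylation (Ac2O, DMAP, Et3N) gives the ketol acetate F2. F2 loses acetate by E1cB with DBU at 0 °C, where only the doubly activated C2–H is removed, to give 26.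

**Step 3.** The most likely failure is poor site selectivity of the borylcupration (boron to the terminal carbon), because the bulky imidodicarbonate may override the electronic bias.
- The fallback sets out from 5 and comes back at 7. Compound 5 is alkylated with 2,3-dibromopropene (K2CO3, DMF) to di-tert-butyl N-(2-bromoprop-2-en-1-yl)imidodicarbonate F3, whose C–Br bond fixes the position of boron. Miyaura borylation (bis(pinacolato)diboron, PdCl2(dppf), KOAc, dioxane, 80 °C) gives 7.

**Step 1.** The most likely failures are self-aldolisation of 1 and erosion of enantiopurity. The erosion would arise by reversible enamine formation from the product during the reaction or on isolation of a small, volatile alpha-branched aldehyde.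
- The fallback sets out from 1 and comes back at 3. Compound 1 is condensed with (S)-1-amino-2-(methoxymethyl)pyrrolidine to propanal SAMP hydrazone F4. F4 is deprotonated (LDA, THF, 0 °C) and alkylated at −100 °C with 4-iodo-2-methylbut-1-ene to the (S)-alkylated hydrazone F5. Ozonolysis (O3, CH2Cl2, −78 °C, then Me2S) cleaves the C=N and the C=CH2 bond in one neutral operation to give 3.

## Further compounds

F1 | step 4 | potassium {1-chloro-2-[bis(tert-butoxycarbonyl)aminomethyl]prop-2-en-1-yl}trifluoroborate (racemic) | [K+].C=C(CN(C(=O)OC(C)(C)C)C(=O)OC(C)(C)C)C(Cl)[B-](F)(F)F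
F2 | step 12 | acetate of ketol 25 | CCCCC[C@@H](C/C=C/CCC(=O)NC/C(=C/Cl)C1C(=O)[C@@H](C)CCC1(C)OC(C)=O)OC
F3 | step 3 | di-tert-butyl N-(2-bromoprop-2-en-1-yl)imidodicarbonate | C=C(Br)CN(C(=O)OC(C)(C)C)C(=O)OC(C)(C)C
F4 | step 1 | (S)-2-(methoxymethyl)-N-[(E)-propylidene]pyrrolidin-1-amine (propanal SAMP hydrazone) | COC[C@@H]1CCCN1/N=C/CC
F5 | step 1 | (S)-N-[(1E,2S)-2,5-dimethylhex-5-en-1-ylidene]-2-(methoxymethyl)pyrrolidin-1-amine | COC[C@@H]1CCCN1/N=C/[C@@H](C)CCC(C)=C
A1 | alternative 1 | (6S)-2-iodo-3,6-dimethylcyclohex-2-en-1-one | CC1=C(I)C(=O)[C@@H](C)CC1
A2 | alternative 1 | tert-butyl N-[(2Z)-3-chloro-2-(tributylstannyl)prop-2-en-1-yl]carbamate | CC(C)(C)OC(=O)NC/C(=C/Cl)[Sn](CCCC)(CCCC)CCCC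
A3 | alternative 2 | (4E,7S)-N-{2-[(5S)-2,5-dimethyl-6-oxocyclohex-1-en-1-yl]-2-oxoethyl}-7-methoxydodec-4-enamide | CCCCC[C@@H](C/C=C/CCC(=O)NCC(=O)C1=C(C)CC[C@H](C)C1=O)OC
A4 | alternative 3 | tert-butyl N-[(5S,8Z)-9-chloro-5,8-dimethyl-4-oxonon-8-en-2-yn-1-yl]carbamate | CC(C)(C)OC(=O)NCC#CC(=O)[C@@H](C)CC/C(C)=C\Cl
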